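**Strategy.** Everything rests on disconnecting the cis-1,3-amino alcohol made up of N, the N–CH carbon shared by rings A and B, the B/C fusion CH and the tertiary carbinol carbon of ring C, with the new C–C and C–O bonds cis on ring C. One intramolecular nitrone–alkene (3+2) cycloaddition forms both bonds, builds ring B and a sacrificial isoxazolidine in the same event, and fixes three stereocentres. Its precursor is a Z-nitrone made from an N-alkylhydroxylamine, tethered by three carbons to the alkene of a spiro butenolide–cyclopentene (rings C and D), and a chiral δ-keto aldehyde with an unmasked ketone, on which the amine freed by N–O cleavage later closes ring A.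

Key step: step 16

Remark on the chemistry: the side-chain ketone is assumed to need no acetal, because an N-alkylhydroxylamine condenses with an aldehyde far faster than with a hindered α-silyloxy ketone; both secondary hydroxyls are carried as TBS ethers.

**Route**

Step 1
Reactants: 1 5-chloropent-1-yne
Product: 3 2-bromo-5-chloropent-1-ene, via bromoboration adduct 2 (not isolated)
Conditions: B-bromo-9-BBN, CH2Cl2, 0 °C; then AcOH, 0 °C to rt
Reagents that add atoms: B-bromo-9-borabicyclo[3.3.1]nonane (BrB1C2CCCC1CCC2)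
Why: syn-bromoboration of the terminal alkyne puts boron on the terminal and bromine on the internal carbon, and protodeboronation of the alkenylborane with acetic acid leaves the 2-bromo-1-alkene (haloboration/protonolysis); no stereocentre is formed.

Step 2
Reactants: 4 (E)-but-2-ene; 5 ethyl glyoxylate
Product: 8 ethyl (2S,3S)-2-hydroxy-3-methylpent-4-enoate, via crotylpotassium 6 (not isolated), via crotyldiisopinocampheylborane 7 (not isolated)
Conditions: 4, n-BuLi, KOt-Bu, THF, −78 to −45 °C; (−)-B-methoxydiisopinocampheylborane [(−)-Ipc2BOMe], then BF3·OEt2, −78 °C; 5 (freshly distilled), −78 °C; NaBO3·4H2O, THF/H2O, rt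
Reagents that add atoms: none
Why: Brown crotylboration through a closed chair transition state, in which the E-crotyl geometry should give the 2,3-anti relation and the isopinocampheyl groups derived from (+)-α-pinene should direct the crotyl unit to the Si face of the formyl group, setting C2 (S) and C3 (S) together.

Step 3
Reactants: 8 ethyl (2S,3S)-2-hydroxy-3-methylpent-4-enoate
Product: 9 ethyl (2S,3S)-2-[(tert-butyldimethylsilyl)oxy]-3-methylpent-4-enoate
Conditions: TBSCl, imidazole, DMF, rt
Reagents that add atoms: tert-butyl(chloro)dimethylsilane (CC(C)(C)[Si](C)(C)Cl)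
Why: standard silylation of a secondary alcohol; the non-chelating TBS ether is what later steers the carbonyl addition in step 6, and no stereocentre is touched.

Step 4
Reactants: 9 ethyl (2S,3S)-2-[(tert-butyldimethylsilyl)oxy]-3-methylpent-4-enoate
Product: 10 (2S,3S)-2-[(tert-butyldimethylsilyl)oxy]-N-methoxy-N,3-dimethylpent-4-enamide
Conditions: MeNH(OMe)·HCl, i-PrMgCl, THF, −20 to 0 °C
Reagents that add atoms: N,O-dimethylhydroxylamine hydrochloride (CNOC.Cl)
Why: aminolysis of the ester by the magnesium amide of N,O-dimethylhydroxylamine (Weinreb amide formation) at low temperature, which should leave the α-silyloxy centre unepimerized.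

Step 5
Reactants: 3 2-bromo-5-chloropent-1-ene; 10 (2S,3S)-2-[(tert-butyldimethylsilyl)oxy]-N-methoxy-N,3-dimethylpent-4-enamide
Product: 12 (3S,4S)-4-[(tert-butyldimethylsilyl)oxy]-9-chloro-3-methyl-6-methylidenenon-1-en-5-one, via alkenyllithium 11 (not isolated)
Conditions: 3, t-BuLi (2 equiv), Et2O, −78 °C; then 10, −78 to −40 °C; aq. NH4Cl
Reagents that add atoms: none
Why: bromine–lithium exchange (the primary chloride is inert at −78 °C) followed by acylation of the alkenyllithium with the Weinreb amide, whose chelated tetrahedral intermediate prevents over-addition and enolization; no new stereocentre.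

Step 6
Reactants: 12 (3S,4S)-4-[(tert-butyldimethylsilyl)oxy]-9-chloro-3-methyl-6-methylidenenon-1-en-5-one; 13 methyl propiolate
Product: 15 methyl (4R,5S,6S)-5-[(tert-butyldimethylsilyl)oxy]-4-(5-chloropent-1-en-2-yl)-4-hydroxy-6-methyloct-7-en-2-ynoate, via lithium acetylide 14 (not isolated)
Conditions: 13, LiN(SiMe3)2, THF, −78 °C; then 12, −78 °C; aq. NH4Cl
Reagents that add atoms: none
Why: 1,2-addition of a lithium acetylide to an α-silyloxy ketone under polar Felkin–Anh control, in which the non-chelating silyloxy group lies anti to the incoming nucleophile and the acetylide passes the α-hydrogen, so the new tertiary carbinol (4R) should carry its oxygen trans to the silyloxy group once ring C is closed.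

Step 7
Reactants: 15 methyl (4R,5S,6S)-5-[(tert-butyldimethylsilyl)oxy]-4-(5-chloropent-1-en-2-yl)-4-hydroxy-6-methyloct-7-en-2-ynoate
Product: 16 (5S)-5-[(1S,2S)-1-[(tert-butyldimethylsilyl)oxy]-2-methylbut-3-en-1-yl]-5-(5-chloropent-1-en-2-yl)-4-methoxyfuran-2(5H)-one
Conditions: NaOMe (0.3 equiv), MeOH, 0 °C to rt
Reagents that add atoms: methanol (CO)
Why: conjugate addition of methoxide to the ynoate and lactonization of the tertiary hydroxyl onto the resulting β-methoxy enoate (tetronate formation from a γ-hydroxy ynoate); the quaternary centre is not involved.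

Step 8
Reactants: 16 (5S)-5-[(1S,2S)-1-[(tert-butyldimethylsilyl)oxy]-2-methylbut-3-en-1-yl]-5-(5-chloropent-1-en-2-yl)-4-methoxyfuran-2(5H)-one
Product: 18 (5S)-5-[(1S,2S)-1-[(tert-butyldimethylsilyl)oxy]-2-methylbut-3-en-1-yl]-5-(5-chloropent-1-en-2-yl)-4-methoxy-3-methylfuran-2(5H)-one, via 3-lithio butenolide 17 (not isolated)
Conditions: LiN(i-Pr)2, THF, −78 °C; MeI, −78 to −20 °C
Reagents that add atoms: iodomethane (CI)
Why: with C5 quaternary, the only acidic position of the tetronate is the vinylic C3–H between the carbonyl and the β-methoxy group, so α-lithiation and C-methylation (known for C5-blocked methyl tetronates) should install the ring-D methyl; no stereocentre changes.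

Step 9
Reactants: 18 (5S)-5-[(1S,2S)-1-[(tert-butyldimethylsilyl)oxy]-2-methylbut-3-en-1-yl]-5-(5-chloropent-1-en-2-yl)-4-methoxy-3-methylfuran-2(5H)-one
Product: 19 (5S,8S,9S)-9-[(tert-butyldimethylsilyl)oxy]-6-(3-chloropropyl)-4-methoxy-3,8-dimethyl-1-oxaspiro[4.4]nona-3,6-dien-2-one
Conditions: second-generation Grubbs catalyst RuCl2(=CHPh)(PCy3)(H2IMes) (5 mol%), CH2Cl2, 40 °C
Reagents that add atoms: none
Why: ring-closing metathesis of the vinyl and 1,1-disubstituted alkenes gives the trisubstituted cyclopentene (ring C), helped by the fully substituted carbon between them, while the tetrasubstituted butenolide alkene is inert; the three stereocentres are carried over unchanged.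

Step 10
Reactants: 19 (5S,8S,9S)-9-[(tert-butyldimethylsilyl)oxy]-6-(3-chloropropyl)-4-methoxy-3,8-dimethyl-1-oxaspiro[4.4]nona-3,6-dien-2-one; 20 tert-butyl N-[(tert-butoxycarbonyl)oxy]carbamate
Product: 22 tert-butyl N-[(tert-butoxycarbonyl)oxy]-N-{3-[(5S,8S,9S)-9-[(tert-butyldimethylsilyl)oxy]-4-methoxy-3,8-dimethyl-2-oxo-1-oxaspiro[4.4]nona-3,6-dien-6-yl]propyl}carbamate, via alkyl iodide 21 (not isolated)
Conditions: K2CO3, NaI (0.2 equiv), DMF, 60 °C
Reagents that add atoms: none
Why: Finkelstein exchange and SN2 N-alkylation of the acidic N,O-bis-Boc-hydroxylamine anion, a standard entry to N-alkylhydroxylamines that excludes over-alkylation and spares the base-stable butenolide.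

Step 11
Reactants: 22 tert-butyl N-[(tert-butoxycarbonyl)oxy]-N-{3-[(5S,8S,9S)-9-[(tert-butyldimethylsilyl)oxy]-4-methoxy-3,8-dimethyl-2-oxo-1-oxaspiro[4.4]nona-3,6-dien-6-yl]propyl}carbamate
Product: 23 N-{3-[(5S,8S,9S)-9-[(tert-butyldimethylsilyl)oxy]-4-methoxy-3,8-dimethyl-2-oxo-1-oxaspiro[4.4]nona-3,6-dien-6-yl]propyl}hydroxylamine
Conditions: CF3CO2H/CH2Cl2 (1:4), 0 °C; cold aq. NaHCO3; used at once
Reagents that add atoms: none
Why: acidolysis of both tert-butoxycarbonyl groups, which the hindered ring-C TBS ether and the tetronate should survive at 0 °C; the hydroxylamine stays protonated (no Cope-type cyclization onto the alkene) until the cold bicarbonate wash.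

Step 12
Reactants: 24 (R)-2-hydroxybutanoic acid
Product: 25 (2R)-2-hydroxy-N-methoxy-N-methylbutanamide
Conditions: MeNH(OMe)·HCl, EDC·HCl, HOBt, N-methylmorpholine, CH2Cl2, 0 °C to rt
Reagents that add atoms: N,O-dimethylhydroxylamine hydrochloride (CNOC.Cl)
Why: carbodiimide/HOBt amide coupling, under which the α-hydroxy stereocentre from the chiral pool is not enolized.

Step 13
Reactants: 25 (2R)-2-hydroxy-N-methoxy-N-methylbutanamide
Product: 26 (2R)-2-[(tert-butyldimethylsilyl)oxy]-N-methoxy-N-methylbutanamide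
Conditions: TBSCl, imidazole, DMF, rt
Reagents that add atoms: tert-butyl(chloro)dimethylsilane (CC(C)(C)[Si](C)(C)Cl)
Why: standard silylation, which protects the carbinol through the organometallic, oxidative and reductive steps that follow.

Step 14
Reactants: 26 (2R)-2-[(tert-butyldimethylsilyl)oxy]-N-methoxy-N-methylbutanamide; 27 5-bromopent-1-ene
Product: 29 (3R)-3-[(tert-butyldimethylsilyl)oxy]non-8-en-4-one, via Grignard reagent 28 (not isolated)
Conditions: 27, Mg, THF, rt; then 26, 0 °C; aq. NH4Cl
Reagents that add atoms: none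
Why: Grignard addition to a Weinreb amide stops at the chelated tetrahedral intermediate, giving the ketone without over-addition and without loss of the α-silyloxy configuration.

Step 15
Reactants: 29 (3R)-3-[(tert-butyldimethylsilyl)oxy]non-8-en-4-one
Product: 31 (6R)-6-[(tert-butyldimethylsilyl)oxy]-5-oxooctanal, via ozonide 30 (not isolated)
Conditions: O3, CH2Cl2, −78 °C; PPh3, −78 °C to rt
Reagents that add atoms: ozone (O=[O+][O-])
Why: ozonolysis of the terminal alkene with reductive work-up gives the aldehyde, while the ketone and silyl ether are inert; the δ-keto aldehyde is used without storage.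

Step 16
Reactants: 23 N-{3-[(5S,8S,9S)-9-[(tert-butyldimethylsilyl)oxy]-4-methoxy-3,8-dimethyl-2-oxo-1-oxaspiro[4.4]nona-3,6-dien-6-yl]propyl}hydroxylamine; 31 (6R)-6-[(tert-butyldimethylsilyl)oxy]-5-oxooctanal
Product: 33 bridged keto isoxazolidine with ring B closed (bis-TBS cycloadduct), via Z-nitrone 32 (not isolated)
Conditions: MgSO4, CH2Cl2, rt; filter, concentrate; PhMe, 110 °C
Reagents that add atoms: none
Why: Condensation of the hydroxylamine with the aldehyde (far faster than with the hindered ketone) gives the Z-aldonitrone, which on heating should add in a concerted, suprafacial (3+2) fashion across the tethered cyclopentene; the closest known reaction type is the intramolecular cycloaddition of N-(4-alkenyl) nitrones to bridged isoxazolidines. Ring B forms in the bridged mode as the seven-membered ring of a 1-aza-8-oxabicyclo[3.2.1]octane (nitrone carbon to the CH end of the alkene), and the isoxazolidine forms as the five-membered ring of the same bicycle (oxygen to the fully substituted alkene carbon). The B/C fusion CH and the tertiary C–O carbon are created cis by the suprafacial addition, with their absolute sense fixed by approach to the ring-C face opposite the methyl group, the silyloxy group and the methoxy-bearing half of ring D. The N–CH centre follows from the Z geometry of the nitrone, which puts its alkyl chain exo, trans to the N-tether, in the bicycle. The step needs bridged rather than fused regiochemistry, secured because the fused mode would demand a C–C bond to the substituted alkene carbon next to the spiro centre, and it needs one alkene face, secured by the three groups on the other face; the ketone is a spectator.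

Step 17
Reactants: 33 bridged keto isoxazolidine (bis-TBS cycloadduct)
Product: 36 bis-TBS ether of the target (rings A–D complete), via amino ketone 34 (not isolated), via cyclic iminium acetate 35 (not isolated)
Conditions: Zn dust, AcOH/THF (1:1), rt to 40 °C; filter; NaBH(OAc)3, 0 °C to rt
Reagents that add atoms: none
Why: zinc in acetic acid cleaves the N–O bond to the 1,3-amino alcohol, the secondary amine condenses with the δ-ketone to a six-membered iminium, and hydride should add axially on the face away from the ring-B/C substituent at the neighbouring N–CH carbon (intramolecular reductive amination under stereoelectronic control), giving the 2,6-cis piperidine and so the ring-A stereocentre.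

Step 18
Reactants: 36 bis-TBS ether of the target
Product: 37 CNP0267781.1 (target)
Conditions: HF·pyridine, pyridine/THF, 0 °C to rt
Reagents that add atoms: none
Why: fluoride-mediated desilylation under non-basic conditions removes both TBS groups without exposing the two carbinols next to the spiro tetronate carbon to alkoxide-induced retro-aldol cleavage or translactonization; no stereocentre is affected.

**Compound list**

1 | 5-chloropent-1-yne | C#CCCCCl | starting material
2 | (Z)-9-(2-bromo-5-chloropent-1-en-1-yl)-9-borabicyclo[3.3.1]nonane (bromoboration adduct) | ClCCC/C(Br)=C/B1C2CCCC1CCC2 | intermediate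
3 | 2-bromo-5-chloropent-1-ene | C=C(Br)CCCCl | intermediate
4 | (E)-but-2-ene | C/C=C/C | starting material
5 | ethyl glyoxylate | CCOC(=O)C=O | starting material
6 | (E)-but-2-enylpotassium (crotylpotassium) | C/C=C/C[K] | intermediate
7 | B-[(E)-but-2-enyl]diisopinocampheylborane, Ipc groups from (+)-α-pinene | C[C@H]1[C@H](B(C/C=C/C)[C@@H]3C[C@@H]4C[C@H]([C@H]3C)C4(C)C)C[C@@H]2C[C@H]1C2(C)C | intermediate
8 | ethyl (2S,3S)-2-hydroxy-3-methylpent-4-enoate | C=C[C@H](C)[C@H](O)C(=O)OCC | intermediate
9 | ethyl (2S,3S)-2-[(tert-butyldimethylsilyl)oxy]-3-methylpent-4-enoate | C=C[C@H](C)[C@H](O[Si](C)(C)C(C)(C)C)C(=O)OCC | intermediate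
10 | (2S,3S)-2-[(tert-butyldimethylsilyl)oxy]-N-methoxy-N,3-dimethylpent-4-enamide | C=C[C@H](C)[C@H](O[Si](C)(C)C(C)(C)C)C(=O)N(C)OC | intermediate
11 | (5-chloropent-1-en-2-yl)lithium | [Li]C(=C)CCCCl | intermediate
12 | (3S,4S)-4-[(tert-butyldimethylsilyl)oxy]-9-chloro-3-methyl-6-methylidenenon-1-en-5-one | C=C[C@H](C)[C@H](O[Si](C)(C)C(C)(C)C)C(=O)C(=C)CCCCl | intermediate
13 | methyl propiolate | C#CC(=O)OC | starting material
14 | lithium (3-methoxy-3-oxoprop-1-yn-1-ide) | [Li]C#CC(=O)OC | intermediate
15 | methyl (4R,5S,6S)-5-[(tert-butyldimethylsilyl)oxy]-4-(5-chloropent-1-en-2-yl)-4-hydroxy-6-methyloct-7-en-2-ynoate | C=C[C@H](C)[C@H](O[Si](C)(C)C(C)(C)C)[C@](O)(C#CC(=O)OC)C(=C)CCCCl | intermediate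
16 | (5S)-5-[(1S,2S)-1-[(tert-butyldimethylsilyl)oxy]-2-methylbut-3-en-1-yl]-5-(5-chloropent-1-en-2-yl)-4-methoxyfuran-2(5H)-one | C=C[C@H](C)[C@H](O[Si](C)(C)C(C)(C)C)[C@]1(C(=C)CCCCl)OC(=O)C=C1OC | intermediate
17 | 3-lithio derivative of 16 | C=C[C@H](C)[C@H](O[Si](C)(C)C(C)(C)C)[C@]1(C(=C)CCCCl)OC(=O)C([Li])=C1OC | intermediate
18 | (5S)-5-[(1S,2S)-1-[(tert-butyldimethylsilyl)oxy]-2-methylbut-3-en-1-yl]-5-(5-chloropent-1-en-2-yl)-4-methoxy-3-methylfuran-2(5H)-one | C=C[C@H](C)[C@H](O[Si](C)(C)C(C)(C)C)[C@]1(C(=C)CCCCl)OC(=O)C(C)=C1OC | intermediate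
19 | (5S,8S,9S)-9-[(tert-butyldimethylsilyl)oxy]-6-(3-chloropropyl)-4-methoxy-3,8-dimethyl-1-oxaspiro[4.4]nona-3,6-dien-2-one | ClCCCC1=C[C@H](C)[C@H](O[Si](C)(C)C(C)(C)C)[C@@]12OC(=O)C(C)=C2OC | intermediate
20 | tert-butyl N-[(tert-butoxycarbonyl)oxy]carbamate | CC(C)(C)OC(=O)NOC(=O)OC(C)(C)C | starting material
21 | (5S,8S,9S)-9-[(tert-butyldimethylsilyl)oxy]-6-(3-iodopropyl)-4-methoxy-3,8-dimethyl-1-oxaspiro[4.4]nona-3,6-dien-2-one | ICCCC1=C[C@H](C)[C@H](O[Si](C)(C)C(C)(C)C)[C@@]12OC(=O)C(C)=C2OC | intermediate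
22 | tert-butyl N-[(tert-butoxycarbonyl)oxy]-N-{3-[(5S,8S,9S)-9-[(tert-butyldimethylsilyl)oxy]-4-methoxy-3,8-dimethyl-2-oxo-1-oxaspiro[4.4]nona-3,6-dien-6-yl]propyl}carbamate | CC(C)(C)OC(=O)ON(CCCC1=C[C@H](C)[C@H](O[Si](C)(C)C(C)(C)C)[C@@]12OC(=O)C(C)=C2OC)C(=O)OC(C)(C)C | intermediate
23 | N-{3-[(5S,8S,9S)-9-[(tert-butyldimethylsilyl)oxy]-4-methoxy-3,8-dimethyl-2-oxo-1-oxaspiro[4.4]nona-3,6-dien-6-yl]propyl}hydroxylamine | ONCCCC1=C[C@H](C)[C@H](O[Si](C)(C)C(C)(C)C)[C@@]12OC(=O)C(C)=C2OC | intermediate
24 | (R)-2-hydroxybutanoic acid | CC[C@@H](O)C(=O)O | starting material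
25 | (2R)-2-hydroxy-N-methoxy-N-methylbutanamide | CC[C@@H](O)C(=O)N(C)OC | intermediate
26 | (2R)-2-[(tert-butyldimethylsilyl)oxy]-N-methoxy-N-methylbutanamide | CC[C@@H](O[Si](C)(C)C(C)(C)C)C(=O)N(C)OC | intermediate
27 | 5-bromopent-1-ene | C=CCCCBr | starting material
28 | pent-4-en-1-ylmagnesium bromide | C=CCCC[Mg]Br | intermediate
29 | (3R)-3-[(tert-butyldimethylsilyl)oxy]non-8-en-4-one | CC[C@@H](O[Si](C)(C)C(C)(C)C)C(=O)CCCC=C | intermediate
30 | secondary ozonide of 29 (3-substituted 1,2,4-trioxolane) | CC[C@@H](O[Si](C)(C)C(C)(C)C)C(=O)CCCC1OCOO1 | intermediate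
31 | (6R)-6-[(tert-butyldimethylsilyl)oxy]-5-oxooctanal | CC[C@@H](O[Si](C)(C)C(C)(C)C)C(=O)CCCC=O | intermediate
32 | (Z)-nitrone from 23 and 31: (6R)-6-[(tert-butyldimethylsilyl)oxy]-5-oxooctan-1-imine N-oxide carrying the 3-(spiro cyclopentenyl)propyl group of 23 on nitrogen | CC[C@@H](O[Si](C)(C)C(C)(C)C)C(=O)CCC/C=[N+](\[O-])CCCC1=C[C@H](C)[C@H](O[Si](C)(C)C(C)(C)C)[C@@]12OC(=O)C(C)=C2OC | intermediate
33 | bridged isoxazolidine: 1-aza-8-oxabicyclo[3.2.1]octane fused to ring C, ring B closed, exo (5R)-5-silyloxy-4-oxoheptyl chain on the N–CH carbon, both TBS ethers in place | CC[C@@H](O[Si](C)(C)C(C)(C)C)C(=O)CCC[C@H]1[C@H]2[C@H](C)[C@H](O[Si](C)(C)C(C)(C)C)[C@@]3(OC(=O)C(C)=C3OC)[C@]2(O4)CCCN14 | intermediate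
34 | amino ketone: ring-B azepane NH with the cis tertiary alcohol on ring C and the pendant δ-keto chain | CC[C@@H](O[Si](C)(C)C(C)(C)C)C(=O)CCC[C@H]1[C@H]2[C@H](C)[C@H](O[Si](C)(C)C(C)(C)C)[C@@]3(OC(=O)C(C)=C3OC)[C@]2(O)CCCN1 | intermediate
35 | cyclic iminium acetate (ring A closed as a tetrahydropyridinium) | CC[C@@H](O[Si](C)(C)C(C)(C)C)C=1CCC[C@H]2[C@H]3[C@H](C)[C@H](O[Si](C)(C)C(C)(C)C)[C@@]4(OC(=O)C(C)=C4OC)[C@]3(O)CCC[N+]=12.CC(=O)[O-] | intermediate
36 | bis-TBS ether of the target (2,6-cis piperidine ring A, rings A–D complete) | CC[C@@H](O[Si](C)(C)C(C)(C)C)[C@H]1CCC[C@H]2[C@H]3[C@H](C)[C@H](O[Si](C)(C)C(C)(C)C)[C@@]4(OC(=O)C(C)=C4OC)[C@]3(O)CCCN12 | intermediate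
37 | CNP0267781.1 | CC[C@@H](O)[C@H]1CCC[C@H]2[C@H]3[C@H](C)[C@H](O)[C@@]4(OC(=O)C(C)=C4OC)[C@]3(O)CCCN12 | target

**Step count.** Total: 18 steps. Longest linear sequence: 13 steps (5 to 37: steps 2–11 and 16–18).

**Steps most likely to fail**

Step 16 (key step). The free hydroxylamine 23 may be lost to Cope-type cyclization onto the ring alkene or to air oxidation before it meets the aldehyde. The nitrone may also decay during the long heating that the hindered trisubstituted alkene demands. Either process would lower the supply of dipole for the bridged addition. The fallback makes the dipole without ever liberating 23. It sets out from chloride 19: NaI in acetone gives the iodide 21 (now isolated), and AgNO2 in Et2O converts it into the nitroalkane F1. Reduction of F1 with Zn/NH4Cl in aqueous EtOH in the presence of aldehyde 31 traps the hydroxylamine as it forms and gives nitrone 32. Heating as in step 16 returns to the route at cycloadduct 33.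

Step 6. Facial discrimination in the acetylide addition may be insufficient (Felkin–Anh and competing transition states), or the enone may be enolized. The fallback reverses the order in which the two carbon groups are attached, so that chelation rather than the Felkin–Anh model sets the carbinol. It sets out from Weinreb amide 10. The lithium acetylide F2 of 3,3,3-triethoxyprop-1-yne (n-BuLi, THF, −78 °C) gives the ynone orthoester F3. The alkenylzinc bromide F4, made from alkenyllithium 11 and ZnBr2, is added in toluene/CH2Cl2 with EtZnCl as chelating Lewis acid. Zinc bridges the ketone and silyloxy oxygens, so the alkenyl group enters past the α-hydrogen and gives the tertiary alcohol F5 with the same configuration as 15. PPTS in wet THF unmasks the ethyl ynoate F6, and NaOMe/MeOH as in step 7 returns to the route at butenolide 16.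

Step 17. After N–O cleavage the transient iminium may be reduced by zinc without stereocontrol, the α-silyloxy ketone may be attacked by zinc, or the α-silyloxy centre may epimerize through the enamine if ring closure is slow. The fallback separates N–O cleavage from ring closure by masking the ketone. It sets out from ketone 29. 1,2-Bis(trimethylsilyloxy)ethane with catalytic TMSOTf (CH2Cl2, −78 to −20 °C) gives the dioxolane F7. Ozonolysis through the ozonide F8 (O3; PPh3) gives the dioxolane aldehyde F9. Condensation with 23 gives the dioxolane nitrone F10, which on heating in toluene gives the dioxolane cycloadduct F11. Zn/AcOH then gives the isolable amino alcohol F12. Aqueous HCl/THF removes the acetal in the absence of zinc (amino ketone 34, iminium 35), and NaBH(OAc)3 closes ring A, returning to the route at 36.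

Further compounds
F1 | step 16 | (5S,8S,9S)-9-[(tert-butyldimethylsilyl)oxy]-4-methoxy-3,8-dimethyl-6-(3-nitropropyl)-1-oxaspiro[4.4]nona-3,6-dien-2-one | [O-][N+](=O)CCCC1=C[C@H](C)[C@H](O[Si](C)(C)C(C)(C)C)[C@@]12OC(=O)C(C)=C2OC
F2 | step 6 | lithium 3,3,3-triethoxyprop-1-yn-1-ide | [Li]C#CC(OCC)(OCC)OCC
F3 | step 6 | (5S,6S)-5-[(tert-butyldimethylsilyl)oxy]-1,1,1-triethoxy-6-methyloct-7-en-2-yn-4-one | C=C[C@H](C)[C@H](O[Si](C)(C)C(C)(C)C)C(=O)C#CC(OCC)(OCC)OCC
F4 | step 6 | (5-chloropent-1-en-2-yl)zinc bromide | Br[Zn]C(=C)CCCCl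
F5 | step 6 | (4R,5S,6S)-5-[(tert-butyldimethylsilyl)oxy]-4-(5-chloropent-1-en-2-yl)-1,1,1-triethoxy-6-methyloct-7-en-2-yn-4-ol | C=C[C@H](C)[C@H](O[Si](C)(C)C(C)(C)C)[C@](O)(C#CC(OCC)(OCC)OCC)C(=C)CCCCl
F6 | step 6 | ethyl (4R,5S,6S)-5-[(tert-butyldimethylsilyl)oxy]-4-(5-chloropent-1-en-2-yl)-4-hydroxy-6-methyloct-7-en-2-ynoate | C=C[C@H](C)[C@H](O[Si](C)(C)C(C)(C)C)[C@](O)(C#CC(=O)OCC)C(=C)CCCCl
F7 | step 17 | 2-[(1R)-1-[(tert-butyldimethylsilyl)oxy]propyl]-2-(pent-4-en-1-yl)-1,3-dioxolane | CC[C@@H](O[Si](C)(C)C(C)(C)C)C1(CCCC=C)OCCO1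
F8 | step 17 | secondary ozonide of F7 (3-substituted 1,2,4-trioxolane) | CC[C@@H](O[Si](C)(C)C(C)(C)C)C1(CCCC2OCOO2)OCCO1
F9 | step 17 | 4-{2-[(1R)-1-[(tert-butyldimethylsilyl)oxy]propyl]-1,3-dioxolan-2-yl}butanal | CC[C@@H](O[Si](C)(C)C(C)(C)C)C1(CCCC=O)OCCO1
F10 | step 17 | (Z)-nitrone from 23 and F9 (dioxolane analogue of 32) | CC[C@@H](O[Si](C)(C)C(C)(C)C)C1(OCCO1)CCC/C=[N+](\[O-])CCCC2=C[C@H](C)[C@H](O[Si](C)(C)C(C)(C)C)[C@@]23OC(=O)C(C)=C3OC
F11 | step 17 | bridged isoxazolidine with dioxolane (dioxolane analogue of 33) | CC[C@@H](O[Si](C)(C)C(C)(C)C)C1(OCCO1)CCC[C@H]2[C@H]3[C@H](C)[C@H](O[Si](C)(C)C(C)(C)C)[C@@]4(OC(=O)C(C)=C4OC)[C@]3(O5)CCCN25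
F12 | step 17 | amino alcohol with dioxolane (dioxolane analogue of 34) | CC[C@@H](O[Si](C)(C)C(C)(C)C)C1(OCCO1)CCC[C@H]2[C@H]3[C@H](C)[C@H](O[Si](C)(C)C(C)(C)C)[C@@]4(OC(=O)C(C)=C4OC)[C@]3(O)CCCN2
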